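**Plan**

- Numbering: ring atoms O1 to C8a in each chroman, and chain C1 to C8 counted outward from ring C2. Retrosynthetic cuts, in order: both Z alkenes chain C7=C8 (olefination), both chain C5–C6 bonds (twofold [3,3] shift), the C5–C5 biaryl bond, then O1–C8a and C4–C4a of each dihydropyran ring.
- Enabling feature: on each half, ring C2 carries a chain with an E-trisubstituted alkene at chain C3=C4 (methyl on chain C4). It is followed by the methylenes chain C5 and C6 and the sp2 carbon chain C7. This is the γ,δ-unsaturated carbonyl array that an orthoester Claisen rearrangement of a chain-C3 isopropenyl carbinol leaves behind.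
- Forward, monomers: one bromo-iodo arene is joined to each linalool antipode (B-alkyl Suzuki, C4–C4a) and the dihydropyran ring is closed by Pd-catalysed O1–C8a etherification. The prenyl alkene is stored as its epoxide, C5 is brominated, one series is borylated, and the two series are Suzuki-coupled at C5.
- Forward, dimer: every operation runs in both directions. The sequence is epoxide to isopropenyl carbinol, Johnson–Claisen, ester to aldehyde, Still–Gennari olefination, MOM removal, saponification.
- Stereochemistry: ring C2 (S in one half, R in the other) is the carbinol carbon of (S)- and (R)-linalool, whose C–O bond is never broken. The E alkenes come from the chair transition state of the Claisen step and the Z alkenes from the Still–Gennari reagent. Residual antipode in either linalool ends up in homochiral dimers, which are diastereomers and can be removed.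

Key step: step 16

Assumption: the target string fixes no biaryl axis; because the halves are constitutionally identical and of opposite C2 configuration, the two atropisomers are mirror images, so the route should give one diastereomer as an axial racemate, and this is taken as the target.

**Route**

Step 1
Reactants: 1 4-methoxy-2-methylaniline
Product: 2 2-iodo-4-methoxy-6-methylaniline
Conditions: NIS, MeCN, 0 °C to rt, dark
Reagents that add atoms: N-iodosuccinimide, O=C1CCC(=O)N1I
Why: Electrophilic aromatic iodination; the amino group is the strongest donor, its para position and one ortho position are blocked, so iodine should enter the only free ortho carbon.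

Step 2
Reactants: 2 2-iodo-4-methoxy-6-methylaniline
Product: 4 2-bromo-1-iodo-5-methoxy-3-methylbenzene, via arenediazonium bromide 3 (not isolated)
Conditions: NaNO2, 48% aq HBr, 0 °C; then CuBr, 48% aq HBr, 0 to 60 °C
Reagents that add atoms: hydrobromic acid, Br; CuBr, [Cu]Br
Why: Sandmeyer bromination replaces NH2 by Br at the same carbon, and the C–I bond and the methyl ether are inert to cold aqueous acid.

Step 3
Reactants: 4 2-bromo-1-iodo-5-methoxy-3-methylbenzene
Product: 6 4-bromo-3-iodo-5-methylphenol, via aryloxydibromoborane 5 (not isolated)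
Conditions: BBr3, CH2Cl2, −78 °C to rt; then H2O
Reagents that add atoms: none
Why: Lewis-acid aryl methyl ether cleavage, placed here because the molecule still holds no acid-sensitive group, so the ether can be exchanged for one that is removable at the end.

Step 4
Reactants: 6 4-bromo-3-iodo-5-methylphenol
Product: 7 2-bromo-1-iodo-5-(methoxymethoxy)-3-methylbenzene
Conditions: MOMCl, i-Pr2NEt, CH2Cl2, 0 °C to rt
Reagents that add atoms: chloromethyl methyl ether, COCCl
Why: O-alkylation of the phenol (MOM protection) gives an acetal that tolerates bases, organometallics, Pd catalysis, peracid and hydride, and falls to dilute acid.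

Step 5
Reactants: 8 (R)-linalool; 7 2-bromo-1-iodo-5-(methoxymethoxy)-3-methylbenzene
Product: 10 (3R)-1-[2-bromo-5-(methoxymethoxy)-3-methylphenyl]-3,7-dimethyloct-6-en-3-ol, via B-alkyl-9-BBN adduct 9 (not isolated)
Conditions: 8, 9-BBN (2 equiv), THF, 0 °C to rt; then 7, Pd(dppf)Cl2 (5 mol %), 3 M aq K3PO4, THF–DMF, 50 °C
Reagents that add atoms: none
Why: Hydroboration followed by B-alkyl Suzuki–Miyaura coupling; 9-BBN adds anti-Markovnikov to the vinyl group far faster than to the trisubstituted alkene, zerovalent palladium inserts into C–I rather than the flanked C–Br, and the carbinol centre is not touched.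

Step 6
Reactants: 10 (3R)-tertiary alcohol
Product: 11 (2R)-6-(methoxymethoxy)-2,8-dimethyl-2-(4-methylpent-3-en-1-yl)chroman
Conditions: Pd(OAc)2 (5 mol %), 2-(di-tert-butylphosphino)-1,1'-binaphthyl (7 mol %), Cs2CO3, toluene, 90 °C
Reagents that add atoms: none
Why: Intramolecular Buchwald–Hartwig-type C–O coupling closes the six-membered ring at O1–C8a; the tertiary alkoxide has no hydrogen for β-hydride elimination, and because only the aryl–O bond is made, the linalool configuration becomes ring C2 with retention.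

Step 7
Reactants: 11 (2R)-chroman
Product: 12 (2S)-2-[2-(3,3-dimethyloxiran-2-yl)ethyl]-6-(methoxymethoxy)-2,8-dimethylchroman (same spatial arrangement at C2; the descriptor changes by priority only; oxirane CH centre undefined)
Conditions: mCPBA, CH2Cl2, 0 °C
Reagents that add atoms: 3-chloroperbenzoic acid, OOC(=O)c1cccc(Cl)c1
Why: Prilezhaev epoxidation of the only alkene shields this site from NBS in the next step and supplies the direct precursor of the isopropenyl carbinol; the new centre forms without control, which is harmless because step 16 erases it.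

Step 8
Reactants: 12 epoxide of the (R)-linalool series
Product: 13 (2S)-5-bromo-2-[2-(3,3-dimethyloxiran-2-yl)ethyl]-6-(methoxymethoxy)-2,8-dimethylchroman
Conditions: NBS (1.0 equiv), MeCN, 0 °C, dark
Reagents that add atoms: N-bromosuccinimide, O=C1CCC(=O)N1Br
Why: Electrophilic aromatic bromination; only C5 and C7 are free, both ortho to the C6 oxygen, and attack at C5 gives the arenium ion that keeps the C4a=C8a double bond in the fused ring (Mills–Nixon-type bond fixation, the bias that sends substitution of 8-methylchroman-6-ols to C5).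

Step 9
Reactants: 13 bromide of the (R)-linalool series
Product: 15 (2S)-2-[2-(3,3-dimethyloxiran-2-yl)ethyl]-6-(methoxymethoxy)-2,8-dimethyl-5-(4,4,5,5-tetramethyl-1,3,2-dioxaborolan-2-yl)chroman, via aryllithium 14 (not isolated)
Conditions: n-BuLi, THF, −78 °C; then i-PrOBpin, −78 °C to rt
Reagents that add atoms: 2-isopropoxy-4,4,5,5-tetramethyl-1,3,2-dioxaborolane, CC(C)OB1OC(C)(C)C(C)(C)O1
Why: Bromine–lithium exchange and borate trapping; the exchange is much faster at −78 °C than ortho-lithiation or attack on a trialkyl epoxide, and the neighbouring MOM oxygen stabilises the aryllithium.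

Step 10
Reactants: 16 (S)-linalool; 7 2-bromo-1-iodo-5-(methoxymethoxy)-3-methylbenzene
Product: 18 (3S)-1-[2-bromo-5-(methoxymethoxy)-3-methylphenyl]-3,7-dimethyloct-6-en-3-ol, via B-alkyl-9-BBN adduct 17 (not isolated)
Conditions: 16, 9-BBN (2 equiv), THF, 0 °C to rt; then 7, Pd(dppf)Cl2 (5 mol %), 3 M aq K3PO4, THF–DMF, 50 °C
Reagents that add atoms: none
Why: Hydroboration and B-alkyl Suzuki–Miyaura coupling as in step 5, with the same vinyl-over-prenyl and C–I-over-C–Br selectivity and an untouched carbinol centre.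

Step 11
Reactants: 18 (3S)-tertiary alcohol
Product: 19 (2S)-6-(methoxymethoxy)-2,8-dimethyl-2-(4-methylpent-3-en-1-yl)chroman
Conditions: Pd(OAc)2 (5 mol %), 2-(di-tert-butylphosphino)-1,1'-binaphthyl (7 mol %), Cs2CO3, toluene, 90 °C
Reagents that add atoms: none
Why: Intramolecular Buchwald–Hartwig-type C–O coupling as in step 6 closes O1–C8a with retention at the carbinol carbon.

Step 12
Reactants: 19 (2S)-chroman
Product: 20 (2R)-2-[2-(3,3-dimethyloxiran-2-yl)ethyl]-6-(methoxymethoxy)-2,8-dimethylchroman (descriptor change by priority only; oxirane CH centre undefined)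
Conditions: mCPBA, CH2Cl2, 0 °C
Reagents that add atoms: 3-chloroperbenzoic acid, OOC(=O)c1cccc(Cl)c1
Why: Prilezhaev epoxidation as in step 7 masks the alkene and prepares the allylic alcohol.

Step 13
Reactants: 20 epoxide of the (S)-linalool series
Product: 21 (2R)-5-bromo-2-[2-(3,3-dimethyloxiran-2-yl)ethyl]-6-(methoxymethoxy)-2,8-dimethylchroman
Conditions: NBS (1.0 equiv), MeCN, 0 °C, dark
Reagents that add atoms: N-bromosuccinimide, O=C1CCC(=O)N1Br
Why: Electrophilic aromatic bromination as in step 8, directed to C5 by the same bond-fixation bias of the fused dihydropyran ring.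

Step 14
Reactants: 21 bromide of the (S)-linalool series; 15 boronate of the (R)-linalool series
Product: 22 (2R,2'S)-2,2'-bis[2-(3,3-dimethyloxiran-2-yl)ethyl]-6,6'-bis(methoxymethoxy)-2,2',8,8'-tetramethyl-5,5'-bichroman
Conditions: Pd2(dba)3 (5 mol %), SPhos (20 mol %), K3PO4, toluene–H2O, 100 °C
Reagents that add atoms: none
Why: Suzuki–Miyaura coupling with a bulky electron-rich biarylphosphine, the ligand class made for tetra-ortho-substituted biaryls; pairing the halide of one series with the boronate of the other secures the heterochiral dimer, and the MOM and trialkyl epoxide groups tolerate the base.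

Step 15
Reactants: 22 bis-epoxide
Product: 23 5,5'-[(2R,2'S)-6,6'-bis(methoxymethoxy)-2,2',8,8'-tetramethyl-5,5'-bichroman-2,2'-diyl]bis(2-methylpent-1-en-3-ol), carbinol centres undefined
Conditions: Al(Oi-Pr)3, toluene, 110 °C
Reagents that add atoms: none
Why: Aluminium alkoxide-promoted epoxide-to-allylic alcohol isomerisation; aluminium binds the oxirane oxygen, the C–O bond at the tertiary carbon loosens, and an isopropoxide ligand removes a proton from a geminal methyl group, leaving OH on chain C3 and the 1,1-disubstituted alkene on chain C4.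

Step 16
Reactants: 23 bis(isopropenyl carbinol); 24 trimethyl orthoacetate
Product: 27 dimethyl (4E,4'E)-7,7'-[(2R,2'S)-6,6'-bis(methoxymethoxy)-2,2',8,8'-tetramethyl-5,5'-bichroman-2,2'-diyl]bis(4-methylhept-4-enoate), via bis(mixed orthoester) 25 (not isolated), via bis(ketene acetal) 26 (not isolated)
Conditions: MeC(OMe)3 (excess), EtCO2H (cat.), xylene, 140 °C, MeOH distilled off
Reagents that add atoms: trimethyl orthoacetate 24, CC(OC)(OC)OC
Why: Propionic acid catalyses exchange of one methoxy group of 24 for each chain-C3 hydroxyl (25), loss of a second methanol gives the mixed ketene acetals 26, and each allyl vinyl ether array then undergoes a concerted [3,3] sigmatropic shift. This is the Johnson orthoester Claisen rearrangement of a secondary 2-methylallylic alcohol, the standard entry to E-trisubstituted 1,5-diene units, run here at two remote and independent termini. Each shift makes the chain C5–C6 σ bond (former =CH2 carbon to former orthoacetate methyl carbon), moves the alkene to chain C3=C4 and delivers the ester carbon as chain C7; no ring is closed and no stereocentre is created. The selectivity needed is E geometry at both new alkenes, and in the chair transition state the chain-C2 substituent on the carbinol carbon sits equatorial because an axial position would bring it into a 1,3-diaxial contact with the acetal methoxy group. Both carbinol epimers converge on the same E alkene because that carbon becomes sp2, so the diastereomer mixture carried since step 7 should collapse to one compound. Ring C2 lies three atoms from the reacting array, and the MOM ethers, chroman ethers and biaryl are inert to a trace of weak acid in a medium kept dry by the orthoester.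

Step 17
Reactants: 27 bis(methyl ester)
Product: 29 (4E,4'E)-7,7'-[(2R,2'S)-6,6'-bis(methoxymethoxy)-2,2',8,8'-tetramethyl-5,5'-bichroman-2,2'-diyl]bis(4-methylhept-4-enal), via bis(aluminium hemiacetal) 28 (not isolated)
Conditions: i-Bu2AlH (2.2 equiv), toluene, −78 °C; then H2O
Reagents that add atoms: none
Why: Partial ester reduction with diisobutylaluminium hydride; at −78 °C the tetrahedral adduct 28 does not collapse before the quench, so each ester should stop at the aldehyde.

Step 18
Reactants: 29 dialdehyde; 30 ethyl 2-[bis(2,2,2-trifluoroethoxy)phosphoryl]propanoate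
Product: 32 diethyl (2Z,2'Z,6E,6'E)-9,9'-[(2R,2'S)-6,6'-bis(methoxymethoxy)-2,2',8,8'-tetramethyl-5,5'-bichroman-2,2'-diyl]bis(2,6-dimethylnona-2,6-dienoate), via potassium phosphonate carbanion 31 (not isolated)
Conditions: 30, KN(SiMe3)2, 18-crown-6, THF, −78 °C; then 29
Reagents that add atoms: ethyl 2-[bis(2,2,2-trifluoroethoxy)phosphoryl]propanoate 30, CCOC(=O)C(C)P(=O)(OCC(F)(F)F)OCC(F)(F)F
Why: Still–Gennari variant of the Horner–Wadsworth–Emmons olefination; the electron-poor phosphonate and the crown-sequestered potassium ion make elimination from the kinetic adduct faster than its reversal, which places the ester cis to the chain (Z) at both termini.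

Step 19
Reactants: 32 bis-MOM diethyl ester
Product: 33 diethyl (2Z,2'Z,6E,6'E)-9,9'-[(2R,2'S)-6,6'-dihydroxy-2,2',8,8'-tetramethyl-5,5'-bichroman-2,2'-diyl]bis(2,6-dimethylnona-2,6-dienoate)
Conditions: aq HCl (cat.), EtOH, 45 °C
Reagents that add atoms: none
Why: Acid-catalysed acetal cleavage; the alcoholic medium intercepts the oxocarbenium ion before the neighbouring phenol can bridge, ethanol matches the ester so nothing transesterifies, and the isolated trisubstituted alkenes and the Z enoates tolerate dilute acid.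

Step 20
Reactants: 33 bisphenol diethyl ester
Product: 35 target diacid CNP0282703.1, via tetralithium salt 34 (not isolated)
Conditions: LiOH, THF–EtOH–H2O, 45 °C, argon; then 1 M HCl
Reagents that add atoms: lithium hydroxide, [Li+].[OH-]
Why: Saponification by acyl–oxygen cleavage; hydroxide is too weak a base to deconjugate or isomerise the Z enoate, and excluding air protects the electron-rich bisphenoxide until acidification.

**Compound list**

1 | 4-methoxy-2-methylaniline | COc1ccc(N)c(C)c1 | starting material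
2 | 2-iodo-4-methoxy-6-methylaniline | COc1cc(C)c(N)c(I)c1 | intermediate
3 | 2-iodo-4-methoxy-6-methylbenzenediazonium bromide (not isolated) | COc1cc(C)c([N+]#N)c(I)c1.[Br-] | intermediate
4 | 2-bromo-1-iodo-5-methoxy-3-methylbenzene | COc1cc(C)c(Br)c(I)c1 | intermediate
5 | (4-bromo-3-iodo-5-methylphenoxy)dibromoborane (not isolated) | Cc1cc(OB(Br)Br)cc(I)c1Br | intermediate
6 | 4-bromo-3-iodo-5-methylphenol | Cc1cc(O)cc(I)c1Br | intermediate
7 | 2-bromo-1-iodo-5-(methoxymethoxy)-3-methylbenzene | COCOc1cc(C)c(Br)c(I)c1 | intermediate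
8 | (R)-linalool | C=C[C@](C)(O)CCC=C(C)C | starting material
9 | 9-BBN adduct of 8, boron on C1, carbinol centre as in 8 (not isolated) | CC(C)=CCC[C@@](C)(O)CCB1C2CCCC1CCC2 | intermediate
10 | (3R)-1-[2-bromo-5-(methoxymethoxy)-3-methylphenyl]-3,7-dimethyloct-6-en-3-ol | COCOc1cc(C)c(Br)c(CC[C@](C)(O)CCC=C(C)C)c1 | intermediate
11 | (2R)-6-(methoxymethoxy)-2,8-dimethyl-2-(4-methylpent-3-en-1-yl)chroman | COCOc1cc(C)c2c(c1)CC[C@@](C)(CCC=C(C)C)O2 | intermediate
12 | (2S)-2-[2-(3,3-dimethyloxiran-2-yl)ethyl]-6-(methoxymethoxy)-2,8-dimethylchroman | COCOc1cc(C)c2c(c1)CC[C@@](C)(CCC3OC3(C)C)O2 | intermediate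
13 | (2S)-5-bromo-2-[2-(3,3-dimethyloxiran-2-yl)ethyl]-6-(methoxymethoxy)-2,8-dimethylchroman | COCOc1cc(C)c2c(c1Br)CC[C@@](C)(CCC3OC3(C)C)O2 | intermediate
14 | C5 aryllithium from 13 (not isolated) | COCOc1cc(C)c2c(c1[Li])CC[C@@](C)(CCC3OC3(C)C)O2 | intermediate
15 | C5 pinacol boronate of the (R)-linalool series | COCOc1cc(C)c2c(c1B3OC(C)(C)C(C)(C)O3)CC[C@@](C)(CCC4OC4(C)C)O2 | intermediate
16 | (S)-linalool | C=C[C@@](C)(O)CCC=C(C)C | starting material
17 | 9-BBN adduct of 16, boron on C1, carbinol centre as in 16 (not isolated) | CC(C)=CCC[C@](C)(O)CCB1C2CCCC1CCC2 | intermediate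
18 | (3S)-1-[2-bromo-5-(methoxymethoxy)-3-methylphenyl]-3,7-dimethyloct-6-en-3-ol | COCOc1cc(C)c(Br)c(CC[C@@](C)(O)CCC=C(C)C)c1 | intermediate
19 | (2S)-6-(methoxymethoxy)-2,8-dimethyl-2-(4-methylpent-3-en-1-yl)chroman | COCOc1cc(C)c2c(c1)CC[C@](C)(CCC=C(C)C)O2 | intermediate
20 | (2R)-2-[2-(3,3-dimethyloxiran-2-yl)ethyl]-6-(methoxymethoxy)-2,8-dimethylchroman | COCOc1cc(C)c2c(c1)CC[C@](C)(CCC3OC3(C)C)O2 | intermediate
21 | (2R)-5-bromo-2-[2-(3,3-dimethyloxiran-2-yl)ethyl]-6-(methoxymethoxy)-2,8-dimethylchroman | COCOc1cc(C)c2c(c1Br)CC[C@](C)(CCC3OC3(C)C)O2 | intermediate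
22 | (2R,2'S)-5,5'-bichroman bis-epoxide, bis-MOM ether | CC4(C)OC4CC[C@@]1(C)CCc2c(c(C)cc(OCOC)c2-c2c(OCOC)cc(C)c3c2CC[C@@](C)(CCC5OC5(C)C)O3)O1 | intermediate
23 | (2R,2'S)-bichroman bis(isopropenyl carbinol), bis-MOM ether (key-step precursor) | C=C(C)C(O)CC[C@@]1(C)CCc2c(c(C)cc(OCOC)c2-c2c(OCOC)cc(C)c3c2CC[C@@](C)(CCC(O)C(C)=C)O3)O1 | intermediate
24 | trimethyl orthoacetate | CC(OC)(OC)OC | starting material
25 | bis(mixed orthoester) of 23 (not isolated) | C=C(C)C(OC(C)(OC)OC)CC[C@@]1(C)CCc2c(c(C)cc(OCOC)c2-c2c(OCOC)cc(C)c3c2CC[C@@](C)(CCC(OC(C)(OC)OC)C(C)=C)O3)O1 | intermediate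
26 | bis(ketene acetal) (not isolated) | C=C(C)C(OC(=C)OC)CC[C@@]1(C)CCc2c(c(C)cc(OCOC)c2-c2c(OCOC)cc(C)c3c2CC[C@@](C)(CCC(OC(=C)OC)C(C)=C)O3)O1 | intermediate
27 | bis[(E)-γ,δ-unsaturated methyl ester], bis-MOM ether (key-step product) | COC(=O)CC/C(C)=C/CC[C@@]1(C)CCc2c(c(C)cc(OCOC)c2-c2c(OCOC)cc(C)c3c2CC[C@@](C)(CC/C=C(\C)CCC(=O)OC)O3)O1 | intermediate
28 | bis(diisobutylaluminium hemiacetal) of 27 (not isolated) | COC(O[Al](CC(C)C)CC(C)C)CC/C(C)=C/CC[C@@]1(C)CCc2c(c(C)cc(OCOC)c2-c2c(OCOC)cc(C)c3c2CC[C@@](C)(CC/C=C(\C)CCC(OC)O[Al](CC(C)C)CC(C)C)O3)O1 | intermediate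
29 | (E,E)-dialdehyde, bis-MOM ether | O=CCC/C(C)=C/CC[C@@]1(C)CCc2c(c(C)cc(OCOC)c2-c2c(OCOC)cc(C)c3c2CC[C@@](C)(CC/C=C(\C)CCC=O)O3)O1 | intermediate
30 | ethyl 2-[bis(2,2,2-trifluoroethoxy)phosphoryl]propanoate | CCOC(=O)C(C)P(=O)(OCC(F)(F)F)OCC(F)(F)F | starting material
31 | potassium carbanion of 30 (not isolated) | CCOC(=O)[C-](C)P(=O)(OCC(F)(F)F)OCC(F)(F)F.[K+] | intermediate
32 | (2Z,2'Z,6E,6'E)-diethyl ester, bis-MOM ether | C/C(=C/CC/C(C)=C/CC[C@@]1(C)CCc2c(c(C)cc(OCOC)c2-c2c(OCOC)cc(C)c3c2CC[C@@](C)(CC/C=C(\C)CC/C=C(/C)C(=O)OCC)O3)O1)C(=O)OCC | intermediate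
33 | (2Z,2'Z,6E,6'E)-diethyl ester, free bisphenol | C/C(=C/CC/C(C)=C/CC[C@@]1(C)CCc2c(c(C)cc(O)c2-c2c(O)cc(C)c3c2CC[C@@](C)(CC/C=C(\C)CC/C=C(/C)C(=O)OCC)O3)O1)C(=O)OCC | intermediate
34 | tetralithium bis(carboxylate) bis(phenoxide) (not isolated) | C/C(=C/CC/C(C)=C/CC[C@@]1(C)CCc2c(c(C)cc([O-])c2-c2c([O-])cc(C)c3c2CC[C@@](C)(CC/C=C(\C)CC/C=C(/C)C(=O)[O-])O3)O1)C(=O)[O-].[Li+].[Li+].[Li+].[Li+] | intermediate
35 | (2Z,2'Z,6E,6'E)-9,9'-[(2R,2'S)-6,6'-dihydroxy-2,2',8,8'-tetramethyl-5,5'-bichroman-2,2'-diyl]bis(2,6-dimethylnona-2,6-dienoic acid), CNP0282703.1 | C/C(=C/CC/C(C)=C/CC[C@@]1(C)CCc2c(c(C)cc(O)c2-c2c(O)cc(C)c3c2CC[C@@](C)(CC/C=C(\C)CC/C=C(/C)C(=O)O)O3)O1)C(=O)O | target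

**Step count**

Total step count: 20. Longest linear sequence: 16 (steps 1–9, then 14–20).

**Steps most likely to fail**

1. Step 14. Transmetalation at a boronate flanked on both sides may be so slow that protodeboronation and hydrodehalogenation outrun C–C bond formation. The fallback is a Negishi coupling, which uses neither boron, water nor base. It sets out from 13: bromine–lithium exchange gives 14, and ZnCl2 in THF converts this into the arylzinc chloride F1. F1 is coupled with 21 under Pd2(dba)3 and RuPhos in THF at 70 °C and comes back to the route at 22.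

2. Step 8 (step 13 is its mirror image). Discrimination between C5 and C7 on the ether may be poor, or a second bromination may compete. The fallback moves the halogenation to the free phenol, where the C5 preference of 8-methylchroman-6-ols is established and a phenoxide reacts with iodine far faster than an isolated alkene does.
   - (R)-linalool series: from 11, HCl in MeOH gives the (2R)-chromanol F2. I2 with aq NaHCO3 in THF at 0 °C gives the (2R)-5-iodochromanol F4. MOMCl and i-Pr2NEt give the (2R)-iodo MOM ether F6, and mCPBA gives the iodo epoxide F8. Iodine–lithium exchange on F8 gives 14, which returns to the route at 15.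
   - (S)-linalool series: the same operations on 19 give the (2S)-chromanol F3, the (2S)-5-iodochromanol F5, the (2S)-iodo MOM ether F7 and the iodo epoxide F9. F9 takes the place of 21 in step 14 and returns at 22.

3. Step 15. A hydride shift at the aluminium-activated oxirane may compete with proton removal, or one of the two epoxides may remain unconverted. The fallback rebuilds the carbinol by cleavage and addition instead of isomerisation. From 22, H5IO6 in THF–Et2O at 0 °C opens and cleaves both oxiranes to give the bis(propanal) F10. Addition of isopropenylmagnesium bromide (THF, −78 °C) to both aldehydes comes back to the route at 23.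

**Further compounds**

F1 | step 14 | [(2S)-2-[2-(3,3-dimethyloxiran-2-yl)ethyl]-6-(methoxymethoxy)-2,8-dimethylchroman-5-yl]zinc chloride | COCOc1cc(C)c2c(c1[Zn]Cl)CC[C@@](C)(CCC3OC3(C)C)O2
F2 | step 8 | (2R)-2,8-dimethyl-2-(4-methylpent-3-en-1-yl)chroman-6-ol | Oc1cc(C)c2c(c1)CC[C@@](C)(CCC=C(C)C)O2
F3 | step 8 | (2S)-2,8-dimethyl-2-(4-methylpent-3-en-1-yl)chroman-6-ol | Oc1cc(C)c2c(c1)CC[C@](C)(CCC=C(C)C)O2
F4 | step 8 | (2R)-5-iodo-2,8-dimethyl-2-(4-methylpent-3-en-1-yl)chroman-6-ol | Oc1cc(C)c2c(c1I)CC[C@@](C)(CCC=C(C)C)O2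
F5 | step 8 | (2S)-5-iodo-2,8-dimethyl-2-(4-methylpent-3-en-1-yl)chroman-6-ol | Oc1cc(C)c2c(c1I)CC[C@](C)(CCC=C(C)C)O2
F6 | step 8 | (2R)-5-iodo-6-(methoxymethoxy)-2,8-dimethyl-2-(4-methylpent-3-en-1-yl)chroman | COCOc1cc(C)c2c(c1I)CC[C@@](C)(CCC=C(C)C)O2
F7 | step 8 | (2S)-5-iodo-6-(methoxymethoxy)-2,8-dimethyl-2-(4-methylpent-3-en-1-yl)chroman | COCOc1cc(C)c2c(c1I)CC[C@](C)(CCC=C(C)C)O2
F8 | step 8 | (2S)-2-[2-(3,3-dimethyloxiran-2-yl)ethyl]-5-iodo-6-(methoxymethoxy)-2,8-dimethylchroman | COCOc1cc(C)c2c(c1I)CC[C@@](C)(CCC3OC3(C)C)O2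
F9 | step 8 | (2R)-2-[2-(3,3-dimethyloxiran-2-yl)ethyl]-5-iodo-6-(methoxymethoxy)-2,8-dimethylchroman | COCOc1cc(C)c2c(c1I)CC[C@](C)(CCC3OC3(C)C)O2
F10 | step 15 | 3,3'-[(2R,2'S)-6,6'-bis(methoxymethoxy)-2,2',8,8'-tetramethyl-5,5'-bichroman-2,2'-diyl]dipropanal | O=CCC[C@@]1(C)CCc2c(c(C)cc(OCOC)c2-c2c(OCOC)cc(C)c3c2CC[C@@](C)(CCC=O)O3)O1
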